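**Retrosynthetic overview**

1. Target 22 comes from Pd-catalysed dearomative C8-prenylation of chromanone acid 20, and 20 from reductive C8-alkylation of the aromatic chromanone acid 18 with cyclobutane aldehyde 8.
2. Aldehyde 8 comes from Norrish α-cleavage of bicyclo[2.1.1]hexan-2-one 7. Ketone 7 comes from a crossed intramolecular [2+2] photocycloaddition of the achiral dienone 6, which makes both cyclobutane bonds C1–C2 (CH–CMe2) and C3–C4 (CH–CH2) in one operation.
3. Enabling feature: on the cyclobutane, the CH2 arm on C1 and the isopropenyl carbon on C3 are cis-1,3 with the CMe2 carbon (C2) between them. These two exocyclic carbons can therefore be joined as a temporary CO–CMe2 bridge (the cyclopentanone ring of 7), and cleaving that bridge leaves exactly CHO and C(CH3)=CH2.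
4. Acid 18 comes from 5,7-dimethoxycoumarin 9: copper-catalysed asymmetric conjugate addition (side-chain centre), Friedel–Crafts tigloylation, quinine-catalysed oxa-Michael closure (pyranone ring), demethylation, lactone opening.
5. Ring order: cyclobutane (inside bicycle 7), then the pyranone ring on the preformed benzene/lactone, then dearomatisation of the carbocycle last.

Key step: step 4

Remark: where a chiral catalyst or ligand sets a stereocentre (steps 4, 6, 8 and 12), both antipodes are available. In steps 4 and 6 whichever antipode delivers the drawn product is taken; in steps 8 and 12 the antipode named is the one expected from the accepted models for the closest substrates, and a reversed sense would be corrected by exchanging the antipode without changing the route.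

**Route**

Step 1
Reactants: 1 2,4-dimethylpenta-1,3-diene
Product: 2 4-chloro-2,4-dimethylpent-2-ene
Conditions: HCl (1.05 equiv, 2 M in Et2O), −40 → 0 °C; used crude
Reagents that add atoms: hydrogen chloride, Cl
Why: Electrophilic hydrochlorination of a 1,3-diene: protonation at the terminal CH2 gives the symmetrical 1,1,3,3-tetramethylallyl cation, and chloride capture at either (identical) terminus should give one tertiary allylic chloride; no stereocentre is formed.

Step 2
Reactants: 2 4-chloro-2,4-dimethylpent-2-ene; 3 acrolein (prop-2-enal)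
Product: 5 4,4,6-trimethylhepta-1,5-dien-3-ol (racemic), via allylzinc chloride 4 (not isolated)
Conditions: Zn dust, THF/sat. aq. NH4Cl, 0 °C → rt
Reagents that add atoms: none
Why: Barbier-type zinc-mediated allylation of an aldehyde: the allylzinc fragment is symmetrical, so attack through either terminus makes the same CMe2–CH(OH) bond, addition to acrolein is 1,2, and the carbinol centre is formed racemic and removed in step 3.

Step 3
Reactants: 5 4,4,6-trimethylhepta-1,5-dien-3-ol
Product: 6 4,4,6-trimethylhepta-1,5-dien-3-one
Conditions: Dess–Martin periodinane, CH2Cl2, 0 °C → rt; used promptly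
Reagents that add atoms: none
Why: Dess–Martin oxidation of a secondary allylic alcohol under neutral conditions should give the vinyl ketone without conjugate addition or double-bond migration (the α-carbon is quaternary), and the racemic stereocentre disappears.

Step 4
Reactants: 6 4,4,6-trimethylhepta-1,5-dien-3-one
Product: 7 (1S,4R)-3,3,5,5-tetramethylbicyclo[2.1.1]hexan-2-one
Conditions: hν (λ = 366 nm), oxazaborolidine from the appropriate enantiomer of α,α-bis(3,5-dimethylphenyl)prolinol and 2,4,6-trifluorophenylboronic acid, activated by AlBr3 (50 mol%), CH2Cl2, −75 °C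
Reagents that add atoms: none
Why: Proposed new method: the Lewis-acid-bound s-cis vinyl ketone absorbs at 366 nm through its red-shifted π–π* band, and in its triplet state the enone β-carbon adds to the internal alkene carbon (1,5-closure, rule of five) to give a 1,4-biradical (α-keto radical and tertiary radical) that combines to the crossed adduct. The closest known reactions are the uncatalysed photocyclisation of 1,5-hexadien-3-ones to bicyclo[2.1.1]hexan-2-ones and the enantioselective intramolecular [2+2] photocycloaddition of cyclic enones under AlBr3-activated chiral oxazaborolidines; what is new is the use of such a catalyst on an acyclic vinyl ketone whose carbonyl lies in the tether. In the numbering of 7, the five-membered ring C1–C2–C3–C4–C6 closes first by 5-exo radical-type attack (bond C6–C4), and the cyclobutane C1–C5–C4–C6 closes by 1,4-biradical combination (bond C1–C5). C1 and C4 are bridgeheads, so their relative configuration (the cis-1,3 pattern of the target) is fixed by the topology of the bicycle, and their absolute configuration should be set by the catalyst, whose aryl group shields one face of the coordinated enone so that the tethered alkene adds to the other. The step needs crossed over parallel regiochemistry, ring closure over hydrogen transfer in the biradical, and reaction of bound over free enone; the two-atom tether and the gem-dimethyl group at C4 of 6 (Thorpe–Ingold effect, no enolisation, and a 1,3-acyl shift that is degenerate because the allyl unit is symmetrical) secure the first, and low temperature with high catalyst loading serves the other two.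

Step 5
Reactants: 7 (1S,4R)-3,3,5,5-tetramethylbicyclo[2.1.1]hexan-2-one
Product: 8 (1S,3S)-2,2-dimethyl-3-(prop-1-en-2-yl)cyclobutane-1-carbaldehyde (cis)
Conditions: hν (λ ≈ 313 nm, Pyrex), pentane, 20 °C, stopped at partial conversion, 7 recycled
Reagents that add atoms: none
Why: Norrish type 1 cleavage of an α,α-dimethyl ketone, as in the photolysis of other 2,2-dimethylcycloalkanones to unsaturated aldehydes: α-cleavage on the quaternary side gives an acyl/tertiary-alkyl biradical in which the acyl carbon takes a hydrogen from a methyl group (the ring hydrogens on C1 and C4 point to the opposite face and cannot be transferred), so CHO and isopropenyl should form without touching either stereocentre.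

Step 6
Reactants: 9 5,7-dimethoxycoumarin; 10 n-pentylmagnesium bromide
Product: 11 (4S)-5,7-dimethoxy-4-pentylchroman-2-one
Conditions: CuBr·SMe2 (5 mol%), 1-[2-(diphenylphosphino)ferrocenyl]ethyldicyclohexylphosphine (6 mol%, using the Josiphos enantiomer that gives 4S), t-BuOMe, −75 °C; aq. NH4Cl
Reagents that add atoms: none
Why: Copper-catalysed asymmetric conjugate addition of a Grignard reagent to a coumarin: the chiral ferrocenyl diphosphine–copper complex selects the face of C3=C4 and should set C4 as S, while the catalysed 1,4-pathway outruns 1,2-attack on the lactone at low temperature.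

Step 7
Reactants: 11 (4S)-5,7-dimethoxy-4-pentylchroman-2-one; 12 tigloyl chloride ((2E)-2-methylbut-2-enoyl chloride)
Product: 14 (4S)-7-hydroxy-5-methoxy-8-[(2E)-2-methylbut-2-enoyl]-4-pentylchroman-2-one, via dimethoxy aryl ketone 13 (not isolated)
Conditions: AlCl3 (3 equiv), CH2Cl2, 0 °C → rt; cold aq. HCl
Reagents that add atoms: none
Why: Friedel–Crafts acylation followed in the same flask by AlCl3 cleavage of the methyl ether ortho to the new ketone: C8 (ortho to 7-OMe, para to 5-OMe) should react in preference to C6, which lies between two methoxy groups, and chelation-assisted demethylation can only occur at 7-OMe, so O7 becomes the single free phenol and the later ring closure can only place the pyranone oxygen para to the side-chain carbon; C4 is untouched and no stereocentre is formed.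

Step 8
Reactants: 14 (4S)-7-hydroxy-5-methoxy-8-[(2E)-2-methylbut-2-enoyl]-4-pentylchroman-2-one
Product: 16 (4S,8R,9R)-5-methoxy-8,9-dimethyl-4-pentyl-3,4,8,9-tetrahydro-2H,10H-pyrano[2,3-h]chromene-2,10-dione (trans-dimethyl), via cis-pyranone 15 (not isolated)
Conditions: quinine (20 mol%), chlorobenzene, rt; then Et3N, rt
Reagents that add atoms: none
Why: Quinine-catalysed intramolecular oxa-Michael addition (6-endo-trig) of the phenol to the tigloyl enone: the alkaloid, acting as general base and hydrogen-bond donor, should control the face of C–O bond formation and set the O–CH(CH3) carbon (C8 of 16) as R, kinetic protonation gives the cis isomer, and Et3N then equilibrates the carbon next to the ketone (C9) through the enol to the diequatorial trans isomer without opening the ring, so C8 is kept.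

Step 9
Reactants: 16 (4S,8R,9R)-5-methoxy-8,9-dimethyl-4-pentyl-3,4,8,9-tetrahydro-2H,10H-pyrano[2,3-h]chromene-2,10-dione
Product: 17 (4S,8R,9R)-5-hydroxy-8,9-dimethyl-4-pentyl-3,4,8,9-tetrahydro-2H,10H-pyrano[2,3-h]chromene-2,10-dione
Conditions: BBr3 (3 equiv), CH2Cl2, −78 → 0 °C; H2O
Reagents that add atoms: none
Why: BBr3 cleavage of an aryl methyl ether at low temperature should leave the aryl lactone and the pyranone intact; any acid-induced epimerisation at C9 can only reinforce the trans arrangement, and C4 and C8 are not enolisable.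

Step 10
Reactants: 17 (4S,8R,9R)-5-hydroxy-8,9-dimethyl-4-pentyl-3,4,8,9-tetrahydro-2H,10H-pyrano[2,3-h]chromene-2,10-dione
Product: 18 (3S)-3-[(2R,3R)-5,7-dihydroxy-2,3-dimethyl-4-oxo-3,4-dihydro-2H-chromen-6-yl]octanoic acid
Conditions: LiOH (4 equiv), THF/H2O, 0 °C; then cold 1 M HCl to pH 3
Reagents that add atoms: lithium hydroxide, [Li+].[OH-]
Why: Saponification of the phenolic lactone, the most electrophilic carbonyl present, followed by cold acidification should give the free dihydroxy acid; the phenolates formed first deactivate the chromanone towards retro-oxa-Michael opening, so C2 and C3 are kept.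

Step 11
Reactants: 18 (3S)-3-[(2R,3R)-5,7-dihydroxy-2,3-dimethyl-4-oxo-3,4-dihydro-2H-chromen-6-yl]octanoic acid; 8 (1S,3S)-2,2-dimethyl-3-(prop-1-en-2-yl)cyclobutane-1-carbaldehyde
Product: 20 (3S)-3-[(2R,3R)-8-{[(1R,3S)-2,2-dimethyl-3-(prop-1-en-2-yl)cyclobutyl]methyl}-5,7-dihydroxy-2,3-dimethyl-4-oxo-3,4-dihydro-2H-chromen-6-yl]octanoic acid, via ortho-quinone methide 19 (not isolated)
Conditions: L-proline (20 mol%), Hantzsch ester (diethyl 2,6-dimethyl-1,4-dihydropyridine-3,5-dicarboxylate, 1.2 equiv), CH2Cl2/EtOH, rt
Reagents that add atoms: none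
Why: Organocatalytic reductive alkylation (Knoevenagel condensation, then transfer hydrogenation by the Hantzsch ester): C8 is the only unsubstituted carbon of the acylphloroglucinol-type ring, its condensation with the aldehyde gives the ortho-quinone methide, which accepts hydride at the exocyclic carbon; the cyclobutane α-centre is not expected to epimerise (its enamine would be an exocyclic alkene on a four-membered ring, and the cis isomer is the more stable one), and no new stereocentre is formed.

Step 12
Reactants: 20 (3S)-3-[(2R,3R)-8-{[(1R,3S)-2,2-dimethyl-3-(prop-1-en-2-yl)cyclobutyl]methyl}-5,7-dihydroxy-2,3-dimethyl-4-oxo-3,4-dihydro-2H-chromen-6-yl]octanoic acid; 21 methyl 3-methylbut-2-en-1-yl carbonate (prenyl methyl carbonate)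
Product: 22 (3S)-3-[(2R,3R,8R)-8-{[(1R,3S)-2,2-dimethyl-3-(prop-1-en-2-yl)cyclobutyl]methyl}-5-hydroxy-2,3-dimethyl-8-(3-methylbut-2-en-1-yl)-4,7-dioxo-3,4,7,8-tetrahydro-2H-chromen-6-yl]octanoic acid (target)
Conditions: Pd2(dba)3 (2.5 mol%), (1R,2R)-N,N'-bis[2-(diphenylphosphino)benzoyl]cyclohexane-1,2-diamine (7.5 mol%), i-Pr2NEt (1.1 equiv), THF, 0 °C → rt; work-up at pH 3
Reagents that add atoms: none
Why: Palladium-catalysed asymmetric allylic alkylation (Tsuji–Trost) used as a dearomatisation: the phloroglucinolate should attack the 1,1-dimethylallyl palladium cation through C8 at the unsubstituted allyl terminus (linear prenyl), O-prenyl products (ester, aryl ether) are re-ionised by zerovalent palladium and funnel to the C-alkylated dienone, C8 is preferred over C6 for steric reasons (primary versus branched substituent), and the chiral diphosphine pocket selects the face of the planar nucleophile and should set C8 as R under catalyst control.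

**Compound list**

1 | 2,4-dimethylpenta-1,3-diene | CC(C)=CC(C)=C | starting material
2 | 4-chloro-2,4-dimethylpent-2-ene | CC(C)=CC(C)(C)Cl | intermediate
3 | acrolein | C=CC=O | starting material
4 | (2,4-dimethylpent-3-en-2-yl)zinc chloride | CC(C)=CC(C)(C)[Zn]Cl | intermediate (not isolated)
5 | 4,4,6-trimethylhepta-1,5-dien-3-ol (racemic) | C=CC(O)C(C)(C)C=C(C)C | intermediate
6 | 4,4,6-trimethylhepta-1,5-dien-3-one | C=CC(=O)C(C)(C)C=C(C)C | intermediate
7 | (1S,4R)-3,3,5,5-tetramethylbicyclo[2.1.1]hexan-2-one | CC1(C)[C@@H]2C[C@H](C1=O)C2(C)C | intermediate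
8 | (1S,3S)-2,2-dimethyl-3-(prop-1-en-2-yl)cyclobutane-1-carbaldehyde (cis) | C=C(C)[C@@H]1C[C@H](C=O)C1(C)C | intermediate
9 | 5,7-dimethoxycoumarin | COc1cc(OC)c2ccc(=O)oc2c1 | starting material
10 | n-pentylmagnesium bromide | CCCCC[Mg]Br | starting material
11 | (4S)-5,7-dimethoxy-4-pentylchroman-2-one | COc1cc(OC)cc2c1[C@@H](CCCCC)CC(=O)O2 | intermediate
12 | tigloyl chloride, (2E)-2-methylbut-2-enoyl chloride | C/C=C(\C)C(=O)Cl | starting material
13 | (4S)-5,7-dimethoxy-8-[(2E)-2-methylbut-2-enoyl]-4-pentylchroman-2-one | COc1cc(OC)c(C(=O)/C(C)=C/C)c2c1[C@@H](CCCCC)CC(=O)O2 | intermediate (not isolated)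
14 | (4S)-7-hydroxy-5-methoxy-8-[(2E)-2-methylbut-2-enoyl]-4-pentylchroman-2-one | COc1cc(O)c(C(=O)/C(C)=C/C)c2c1[C@@H](CCCCC)CC(=O)O2 | intermediate
15 | (4S,8R,9S)-5-methoxy-8,9-dimethyl-4-pentyl-3,4,8,9-tetrahydro-2H,10H-pyrano[2,3-h]chromene-2,10-dione (cis-dimethyl) | COc1cc2O[C@H](C)[C@H](C)C(=O)c2c3c1[C@@H](CCCCC)CC(=O)O3 | intermediate (not isolated)
16 | (4S,8R,9R)-5-methoxy-8,9-dimethyl-4-pentyl-3,4,8,9-tetrahydro-2H,10H-pyrano[2,3-h]chromene-2,10-dione (trans-dimethyl) | COc1cc2O[C@H](C)[C@@H](C)C(=O)c2c3c1[C@@H](CCCCC)CC(=O)O3 | intermediate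
17 | (4S,8R,9R)-5-hydroxy-8,9-dimethyl-4-pentyl-3,4,8,9-tetrahydro-2H,10H-pyrano[2,3-h]chromene-2,10-dione | Oc1cc2O[C@H](C)[C@@H](C)C(=O)c2c3c1[C@@H](CCCCC)CC(=O)O3 | intermediate
18 | (3S)-3-[(2R,3R)-5,7-dihydroxy-2,3-dimethyl-4-oxo-3,4-dihydro-2H-chromen-6-yl]octanoic acid | CCCCC[C@@H](CC(=O)O)c1c(O)cc2O[C@H](C)[C@@H](C)C(=O)c2c1O | intermediate
19 | ortho-quinone methide from 18 and 8 (8-cyclobutylmethylidene-5-hydroxy-4,7-dioxo form; exocyclic alkene geometry not fixed) | CCCCC[C@@H](CC(=O)O)C1=C(O)C2=C(O[C@H](C)[C@@H](C)C2=O)C(=C[C@H]3C[C@@H](C(C)=C)C3(C)C)C1=O | intermediate (not isolated)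
20 | (3S)-3-[(2R,3R)-8-{[(1R,3S)-2,2-dimethyl-3-(prop-1-en-2-yl)cyclobutyl]methyl}-5,7-dihydroxy-2,3-dimethyl-4-oxo-3,4-dihydro-2H-chromen-6-yl]octanoic acid | CCCCC[C@@H](CC(=O)O)c1c(O)c(C[C@H]3C[C@@H](C(C)=C)C3(C)C)c2O[C@H](C)[C@@H](C)C(=O)c2c1O | intermediate
21 | methyl 3-methylbut-2-en-1-yl carbonate | CC(C)=CCOC(=O)OC | starting material
22 | (3S)-3-[(2R,3R,8R)-8-{[(1R,3S)-2,2-dimethyl-3-(prop-1-en-2-yl)cyclobutyl]methyl}-5-hydroxy-2,3-dimethyl-8-(3-methylbut-2-en-1-yl)-4,7-dioxo-3,4,7,8-tetrahydro-2H-chromen-6-yl]octanoic acid | C=C(C)[C@@H]1C[C@H](C[C@@]2(CC=C(C)C)C(=O)C([C@@H](CCCCC)CC(=O)O)=C(O)C3=C2O[C@H](C)[C@@H](C)C3=O)C1(C)C | target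

**Step count and risks**

Total step count: 12. Longest linear sequence: 7 steps (steps 6–12 from 9; the aldehyde branch, steps 1–5 followed by 11 and 12, is equally long).

Three steps most likely to fail:

Step 4 (Proposed new method). What may go wrong: insufficient enantioface discrimination because unbound dienone also absorbs and reacts (racemic background); thermal Lewis-acid-induced ene-type cyclisation of the trisubstituted alkene onto the activated enone; hydrogen transfer in the 1,4-biradical in place of ring closure. The fallback replaces asymmetric catalysis by a resolution and uses only known chemistry. It sets out from 6: direct irradiation without catalyst (λ ≥ 350 nm, pentane), the known photocyclisation of 1,5-hexadien-3-ones, should give racemic 3,3,5,5-tetramethylbicyclo[2.1.1]hexan-2-one F1. Norrish cleavage as in step 5 should give the racemic cis aldehyde F2. Condensation with (1R,2R)-N,N'-dimethyl-1,2-diphenylethane-1,2-diamine (Et2O, 4 Å molecular sieves, rt) should give two diastereomeric imidazolidines, the (1S,3S)-cyclobutyl aminal F3 and the (1R,3R)-cyclobutyl aminal F4, which are separated by chromatography. Hydrolysis of F3 (dilute aq. HCl, Et2O, 0 °C) comes back to the route at 8.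

Step 5. What may go wrong: over-irradiation, since the product aldehyde absorbs in the same region and can undergo secondary α-cleavage, γ-hydrogen abstraction or intramolecular oxetane formation with the nearby isopropenyl group, and unproductive recombination of the biradical. The fallback is a non-photochemical cleavage of the same CO–CMe2 bond and sets out from 7. Baeyer–Villiger oxidation (mCPBA, NaHCO3, CH2Cl2; the tertiary carbon migrates) should give (1S,5R)-4,4,6,6-tetramethyl-3-oxabicyclo[3.1.1]heptan-2-one F5. Methanolysis (NaOMe, MeOH) should open the strained lactone to methyl (1S,3R)-3-(2-hydroxypropan-2-yl)-2,2-dimethylcyclobutane-1-carboxylate F6. E2 dehydration of the tertiary alcohol (POCl3, pyridine, 0 °C) should give methyl (1S,3S)-2,2-dimethyl-3-(prop-1-en-2-yl)cyclobutane-1-carboxylate F7. Reduction with DIBAL-H (CH2Cl2, −78 °C) comes back to the route at 8.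

Step 12. What may go wrong: poor control of the site of C–C bond formation (C8 versus C6 versus oxygen), of the allyl terminus (linear versus branched) and of the face of the planar nucleophile with the hindered 1,1-dimethylallyl electrophile. The fallback sets out from 20 and installs the prenyl group in two stages. Palladium-catalysed asymmetric dearomative allylation with allyl methyl carbonate (Pd2(dba)3, the same diphosphine, THF), the parent and best-behaved electrophile of this reaction class, should give the 8-allyl dienone acid F8. Cross-metathesis with 2-methylbut-2-ene (second-generation Grubbs catalyst, CH2Cl2, 40 °C; the 1,1-disubstituted isopropenyl group should not react) comes back to the route at 22.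

Further compounds
F1 | step 4 | racemic 3,3,5,5-tetramethylbicyclo[2.1.1]hexan-2-one | CC1(C)[C@@H]2C[C@H](C1=O)C2(C)C.CC1(C)[C@H]2C[C@@H](C1=O)C2(C)C
F2 | step 4 | racemic cis-2,2-dimethyl-3-(prop-1-en-2-yl)cyclobutane-1-carbaldehyde | C=C(C)[C@@H]1C[C@H](C=O)C1(C)C.C=C(C)[C@H]1C[C@@H](C=O)C1(C)C
F3 | step 4 | (4R,5R)-2-[(1S,3S)-2,2-dimethyl-3-(prop-1-en-2-yl)cyclobutyl]-1,3-dimethyl-4,5-diphenylimidazolidine | CN1[C@H](c2ccccc2)[C@@H](c2ccccc2)N(C)C1[C@H]3C[C@@H](C(C)=C)C3(C)C
F4 | step 4 | (4R,5R)-2-[(1R,3R)-2,2-dimethyl-3-(prop-1-en-2-yl)cyclobutyl]-1,3-dimethyl-4,5-diphenylimidazolidine | CN1[C@H](c2ccccc2)[C@@H](c2ccccc2)N(C)C1[C@@H]3C[C@H](C(C)=C)C3(C)C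
F5 | step 5 | (1S,5R)-4,4,6,6-tetramethyl-3-oxabicyclo[3.1.1]heptan-2-one | CC1(C)[C@@H]2C[C@H](C(=O)O1)C2(C)C
F6 | step 5 | methyl (1S,3R)-3-(2-hydroxypropan-2-yl)-2,2-dimethylcyclobutane-1-carboxylate | COC(=O)[C@H]1C[C@@H](C(C)(C)O)C1(C)C
F7 | step 5 | methyl (1S,3S)-2,2-dimethyl-3-(prop-1-en-2-yl)cyclobutane-1-carboxylate | COC(=O)[C@H]1C[C@@H](C(C)=C)C1(C)C
F8 | step 12 | (3S)-3-[(2R,3R,8R)-8-allyl-8-{[(1R,3S)-2,2-dimethyl-3-(prop-1-en-2-yl)cyclobutyl]methyl}-5-hydroxy-2,3-dimethyl-4,7-dioxo-3,4,7,8-tetrahydro-2H-chromen-6-yl]octanoic acid | C=C(C)[C@@H]1C[C@H](C[C@@]2(CC=C)C(=O)C([C@@H](CCCCC)CC(=O)O)=C(O)C3=C2O[C@H](C)[C@@H](C)C3=O)C1(C)C
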